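**Strategy.** Everything rests on opening ring C at the C3–C4 bond. In the 2,3-dihydro form, C3 with its hydroxyl and the C4 carbonyl are an α-ketol, the product of a benzoin union of two formyl carbons. A thiazolylidene therefore forges C3–C4 and closes ring C in one operation from a dialdehyde: a ring A salicylaldehyde whose phenolic oxygen (O1) carries a CH(Ar)–CHO unit (C2, C3; Ar = ring B). The C2/C3 configuration is irrelevant because dehydrogenation follows. O5 is carried as an isopropyl ether, so that the final unmasking is a chelation-assisted cleavage of the only secondary alkyl ether among five methoxy groups.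

Key step: step 11

Remark: the target is achiral; compounds 12–16 are racemic, and the two stereocentres of 16 are removed in step 12, so no absolute control is attempted.

Step 1
Reactants: 1 3-hydroxy-4,5-dimethoxybenzaldehyde
Product: 2 3-(benzyloxy)-4,5-dimethoxybenzaldehyde
Conditions: BnBr, K2CO3, DMF, rt
Reagents that add atoms: benzyl bromide, BrCc1ccccc1
Why: Williamson etherification of the only phenol; benzyl is chosen because it can later be removed by hydrogenolysis without touching an isopropyl ether.

Step 2
Reactants: 2 3-(benzyloxy)-4,5-dimethoxybenzaldehyde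
Product: 4 3-(benzyloxy)-4,5-dimethoxyphenol, via aryl formate 3 (not isolated)
Conditions: mCPBA, CH2Cl2, 0 °C → rt; aq. NaHCO3 wash; then K2CO3 (cat.), MeOH, rt
Reagents that add atoms: 3-chloroperoxybenzoic acid, OOC(=O)c1cccc(Cl)c1
Why: Baeyer–Villiger oxidation, in which the electron-rich aryl group migrates to give the aryl formate, followed by mild methanolysis; this turns the formyl-bearing carbon into the future C5–O.

Step 3
Reactants: 4 3-(benzyloxy)-4,5-dimethoxyphenol
Product: 5 1-(benzyloxy)-2,3-dimethoxy-5-(propan-2-yloxy)benzene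
Conditions: 2-bromopropane (excess), K2CO3, DMF, 60 °C
Reagents that add atoms: 2-bromopropane, CC(C)Br
Why: Williamson alkylation of the phenoxide with a secondary bromide; the isopropyl ether marks this oxygen (the later O5) for selective removal at the end.

Step 4
Reactants: 5 1-(benzyloxy)-2,3-dimethoxy-5-(propan-2-yloxy)benzene
Product: 6 2,3-dimethoxy-5-(propan-2-yloxy)phenol
Conditions: H2 (1 atm), 10% Pd/C, EtOAc/MeOH, rt
Reagents that add atoms: none
Why: Catalytic hydrogenolysis cleaves only the benzylic C–O bond; methyl and isopropyl aryl ethers are inert.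

Step 5
Reactants: 6 2,3-dimethoxy-5-(propan-2-yloxy)phenol
Product: 8 2-hydroxy-3,4-dimethoxy-6-(propan-2-yloxy)benzaldehyde, via magnesium salicyl alkoxide 7 (not isolated)
Conditions: MgCl2, Et3N, paraformaldehyde, MeCN, reflux; aq. HCl work-up
Reagents that add atoms: formaldehyde (from paraformaldehyde), C=O
Why: Magnesium-mediated ortho-formylation (Casnati–Skattebøl): the magnesium phenoxide delivers formaldehyde to the one free ortho carbon (the other bears a methoxy group), and a second formaldehyde oxidises the hydroxymethyl stage by hydride transfer.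

Step 6
Reactants: 9 3,4,5-trimethoxyphenylacetic acid
Product: 10 methyl 2-(3,4,5-trimethoxyphenyl)acetate
Conditions: MeOH, H2SO4 (cat.), reflux
Reagents that add atoms: methanol, CO
Why: Fischer esterification, driven by the solvent excess of methanol.

Step 7
Reactants: 10 methyl 2-(3,4,5-trimethoxyphenyl)acetate
Product: 12 methyl 2-bromo-2-(3,4,5-trimethoxyphenyl)acetate (racemic), via silyl ketene acetal 11 (not isolated)
Conditions: LiN(SiMe3)2, Me3SiCl, THF, −78 °C; then NBS, −78 → 0 °C
Reagents that add atoms: N-bromosuccinimide, O=C1CCC(=O)N1Br; chlorotrimethylsilane, C[Si](C)(C)Cl (its silyl group is carried by 11 only)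
Why: α-Bromination of an ester through its ketene silyl acetal, which is far more nucleophilic toward NBS than the trimethoxyarene, so ring bromination and enolate self-alkylation should be avoided.

Step 8
Reactants: 8 2-hydroxy-3,4-dimethoxy-6-(propan-2-yloxy)benzaldehyde; 12 methyl 2-bromo-2-(3,4,5-trimethoxyphenyl)acetate (racemic)
Product: 13 methyl 2-[2-formyl-5,6-dimethoxy-3-(propan-2-yloxy)phenoxy]-2-(3,4,5-trimethoxyphenyl)acetate (racemic)
Conditions: K2CO3, DMF, rt
Reagents that add atoms: none
Why: Williamson O-alkylation (SN2) of the salicylaldehyde phenoxide by a benzylic α-bromo ester; weak base and room temperature should keep the acidic α-hydrogen of the product from attacking the ortho formyl group.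

Step 9
Reactants: 13 methyl 2-[2-formyl-5,6-dimethoxy-3-(propan-2-yloxy)phenoxy]-2-(3,4,5-trimethoxyphenyl)acetate (racemic)
Product: 14 2-[2-(hydroxymethyl)-5,6-dimethoxy-3-(propan-2-yloxy)phenoxy]-2-(3,4,5-trimethoxyphenyl)ethan-1-ol (racemic)
Conditions: LiAlH4, THF, 0 °C; Fieser work-up
Reagents that add atoms: none
Why: Hydride reduction of both the ester and the aryl aldehyde to primary alcohols, which avoids an unselective partial reduction; aryl alkyl ethers are inert.

Step 10
Reactants: 14 2-[2-(hydroxymethyl)-5,6-dimethoxy-3-(propan-2-yloxy)phenoxy]-2-(3,4,5-trimethoxyphenyl)ethan-1-ol (racemic)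
Product: 15 3,4-dimethoxy-2-[2-oxo-1-(3,4,5-trimethoxyphenyl)ethoxy]-6-(propan-2-yloxy)benzaldehyde (racemic)
Conditions: Dess–Martin periodinane (2.4 equiv), pyridine, CH2Cl2, 0 °C → rt; crude product used at once
Reagents that add atoms: none
Why: Dess–Martin oxidation of both primary alcohols under near-neutral, chloride-free conditions, which should spare the acid-labile trialkoxybenzylic position and not enolise the new α-aryloxy aldehyde.

Step 11
Reactants: 15 3,4-dimethoxy-2-[2-oxo-1-(3,4,5-trimethoxyphenyl)ethoxy]-6-(propan-2-yloxy)benzaldehyde (racemic)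
Product: 16 racemic trans-3-hydroxy-7,8-dimethoxy-5-(propan-2-yloxy)-2-(3,4,5-trimethoxyphenyl)chroman-4-one ((2R,3R) enantiomer drawn)
Conditions: 3-ethyl-5-(2-hydroxyethyl)-4-methylthiazolium bromide (20 mol%), Et3N (40 mol%), degassed THF/t-BuOH, 50 °C, Ar
Reagents that add atoms: none
Why: Et3N deprotonates the thiazolium salt to its thiazol-2-ylidene, which adds to a formyl group and, after proton transfer, gives an enaminol (Breslow intermediate) that attacks the second formyl carbon to forge C3–C4; collapse of the adduct releases the carbene and the α-ketol. The closest known reaction type is the carbene-catalysed intramolecular crossed benzoin (acyloin) cyclisation of aryl-ether-tethered carbonyl pairs to 3-hydroxychroman-4-ones. Ring C closes in the 6-exo-trig mode. The new C3 stereocentre is under thermodynamic control, since C3 epimerises through the enediol in the presence of Et3N and the 2,3-trans isomer with both substituents equatorial should prevail (racemic, as C2 of 15 is racemic and nothing chiral is present). The step needs ring closure to outrun expulsion of the α-aryloxide from an enaminol formed at the aliphatic aldehyde and aldol reactions of the acidic C2–H; the six-membered transition state set up by the ortho ether tether, the modest leaving-group ability of the electron-rich trialkoxyphenoxide and the low base loading should secure this. Which aldehyde serves as acyl donor is not critical, because the regioisomeric 4-hydroxy-3-ketone would tautomerise through the same enediol to 16 or be oxidised to the same flavonol in step 12.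

Step 12
Reactants: 16 racemic trans-3-hydroxy-7,8-dimethoxy-5-(propan-2-yloxy)-2-(3,4,5-trimethoxyphenyl)chroman-4-one
Product: 17 3-hydroxy-7,8-dimethoxy-5-(propan-2-yloxy)-2-(3,4,5-trimethoxyphenyl)-4H-chromen-4-one
Conditions: I2 (0.2 equiv), DMSO, 110 °C
Reagents that add atoms: none
Why: Iodine-mediated dehydrogenation of the enolisable ketol across C2–C3, with DMSO reoxidising HI to I2, gives the fully conjugated 3-hydroxy-4-pyranone and removes both stereocentres; catalytic iodine limits ring iodination.

Step 13
Reactants: 17 3-hydroxy-7,8-dimethoxy-5-(propan-2-yloxy)-2-(3,4,5-trimethoxyphenyl)-4H-chromen-4-one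
Product: 18 3,5-dihydroxy-7,8-dimethoxy-2-(3,4,5-trimethoxyphenyl)-4H-chromen-4-one (3,5-dihydroxy-7,8,3',4',5'-pentamethoxyflavone)
Conditions: BCl3 (3 equiv), CH2Cl2, −78 → 0 °C; then MeOH, aq. HCl
Reagents that add atoms: none
Why: Lewis-acid ether cleavage: BCl3 held between the C4 carbonyl and O5 ionises the secondary isopropyl–oxygen bond far faster than any methyl ether, and the boron chelate is hydrolysed on work-up.

**Compound list**

1 | 3-hydroxy-4,5-dimethoxybenzaldehyde | COc1cc(C=O)cc(O)c1OC | starting material
2 | 3-(benzyloxy)-4,5-dimethoxybenzaldehyde | COc1cc(C=O)cc(OCc2ccccc2)c1OC | intermediate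
3 | 3-(benzyloxy)-4,5-dimethoxyphenyl formate | COc1cc(OC=O)cc(OCc2ccccc2)c1OC | intermediate (not isolated)
4 | 3-(benzyloxy)-4,5-dimethoxyphenol | COc1cc(O)cc(OCc2ccccc2)c1OC | intermediate
5 | 1-(benzyloxy)-2,3-dimethoxy-5-(propan-2-yloxy)benzene | COc1cc(OC(C)C)cc(OCc2ccccc2)c1OC | intermediate
6 | 2,3-dimethoxy-5-(propan-2-yloxy)phenol | COc1cc(OC(C)C)cc(O)c1OC | intermediate
7 | 2-(hydroxymethyl)-5,6-dimethoxy-3-(propan-2-yloxy)phenol (present as its magnesium salt) | COc1cc(OC(C)C)c(CO)c(O)c1OC | intermediate (not isolated)
8 | 2-hydroxy-3,4-dimethoxy-6-(propan-2-yloxy)benzaldehyde | COc1cc(OC(C)C)c(C=O)c(O)c1OC | intermediate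
9 | 3,4,5-trimethoxyphenylacetic acid | COc1cc(CC(=O)O)cc(OC)c1OC | starting material
10 | methyl 2-(3,4,5-trimethoxyphenyl)acetate | COC(=O)Cc1cc(OC)c(OC)c(OC)c1 | intermediate
11 | [1-methoxy-2-(3,4,5-trimethoxyphenyl)ethenyl]oxy(trimethyl)silane (E/Z mixture) | COC(O[Si](C)(C)C)=Cc1cc(OC)c(OC)c(OC)c1 | intermediate (not isolated)
12 | methyl 2-bromo-2-(3,4,5-trimethoxyphenyl)acetate (racemic) | COC(=O)C(Br)c1cc(OC)c(OC)c(OC)c1 | intermediate
13 | methyl 2-[2-formyl-5,6-dimethoxy-3-(propan-2-yloxy)phenoxy]-2-(3,4,5-trimethoxyphenyl)acetate (racemic) | COC(=O)C(Oc1c(OC)c(OC)cc(OC(C)C)c1C=O)c1cc(OC)c(OC)c(OC)c1 | intermediate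
14 | 2-[2-(hydroxymethyl)-5,6-dimethoxy-3-(propan-2-yloxy)phenoxy]-2-(3,4,5-trimethoxyphenyl)ethan-1-ol (racemic) | OCC(Oc1c(OC)c(OC)cc(OC(C)C)c1CO)c1cc(OC)c(OC)c(OC)c1 | intermediate
15 | 3,4-dimethoxy-2-[2-oxo-1-(3,4,5-trimethoxyphenyl)ethoxy]-6-(propan-2-yloxy)benzaldehyde (racemic) | O=CC(Oc1c(OC)c(OC)cc(OC(C)C)c1C=O)c1cc(OC)c(OC)c(OC)c1 | intermediate (key-step precursor)
16 | racemic trans-3-hydroxy-7,8-dimethoxy-5-(propan-2-yloxy)-2-(3,4,5-trimethoxyphenyl)chroman-4-one, (2R,3R) enantiomer drawn | COc1cc([C@H]2Oc3c(OC)c(OC)cc(OC(C)C)c3C(=O)[C@@H]2O)cc(OC)c1OC | intermediate (key-step product)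
17 | 3-hydroxy-7,8-dimethoxy-5-(propan-2-yloxy)-2-(3,4,5-trimethoxyphenyl)-4H-chromen-4-one | COc1cc(-c2oc3c(OC)c(OC)cc(OC(C)C)c3c(=O)c2O)cc(OC)c1OC | intermediate
18 | 3,5-dihydroxy-7,8-dimethoxy-2-(3,4,5-trimethoxyphenyl)-4H-chromen-4-one | COc1cc(-c2oc3c(OC)c(OC)cc(O)c3c(=O)c2O)cc(OC)c1OC | target

**Totals.** Total step count: 13. Longest linear sequence: 11 steps (steps 1–5 and 8–13, from 1); the ring B branch (steps 6–7) joins at step 8.

**Steps most likely to fail**

1. Step 11. The carbene may add to the more electrophilic aliphatic formyl group, and the resulting enaminol may expel the aryloxide (internal redox to an acyl azolium, ending in an aryl ester) faster than it closes the ring. Base-induced aldol closure of the acidic C2–H onto the aromatic aldehyde, or ring opening of the ketol, are further drains. Fallback, setting out from 15 and returning at 16: the C3–C4 bond would be made reductively. SmI2 in THF/t-BuOH at −78 °C → rt should effect intramolecular pinacol coupling to 7,8-dimethoxy-5-(propan-2-yloxy)-2-(3,4,5-trimethoxyphenyl)chromane-3,4-diol F1 (diastereomer mixture). DDQ in CH2Cl2 at rt should then oxidise only the C4 carbinol, which is benzylic to the trioxygenated ring A, to give 16 as a cis/trans mixture. Et3N would equilibrate this toward trans, and step 12 accepts either isomer.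

2. Step 10. The double oxidation may go astray by ionisation of the 2,4,6-trioxygenated benzylic alcohol, by lactol formation after the first oxidation and over-oxidation to a seven-membered lactone, or by enolisation and hydration of the α-aryloxy aldehyde during isolation. Fallback, setting out from 13 and returning at 15, which avoids diol 14 altogether: the aryl aldehyde of 13 would be masked with HC(OMe)3 and cat. pyridinium p-toluenesulfonate in MeOH as methyl 2-[2-(dimethoxymethyl)-5,6-dimethoxy-3-(propan-2-yloxy)phenoxy]-2-(3,4,5-trimethoxyphenyl)acetate F2. DIBAL-H in CH2Cl2 at −78 °C should stop at the aldehyde stage of the α-aryloxy ester to give 2-[2-(dimethoxymethyl)-5,6-dimethoxy-3-(propan-2-yloxy)phenoxy]-2-(3,4,5-trimethoxyphenyl)acetaldehyde F3. Brief treatment with pyridinium p-toluenesulfonate in wet acetone should unmask the very labile trialkoxybenzaldehyde acetal to give 15.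

3. Step 8. After O-alkylation, carbonate may remove the acidic α-hydrogen of the new ester and the carbanion may close onto the ortho formyl group (intramolecular aldol to a dihydrobenzofuranol). Alternatively the hindered, hydrogen-bonded phenoxide may react so slowly that the benzylic bromide is lost to solvolysis. Fallback, setting out from 10 (and 8) and returning at 13, which forms the ether without base: the lithium enolate of 10 (LiN(SiMe3)2, THF, −78 °C) would be hydroxylated with 3-phenyl-2-(phenylsulfonyl)oxaziridine to methyl 2-hydroxy-2-(3,4,5-trimethoxyphenyl)acetate F4 (racemic). Mitsunobu coupling of F4 with phenol 8 (PPh3, diisopropyl azodicarboxylate, THF, 0 °C → rt) should then give 13.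

**Further compounds**

F1 | step 11 | 7,8-dimethoxy-5-(propan-2-yloxy)-2-(3,4,5-trimethoxyphenyl)chromane-3,4-diol (diastereomer mixture, racemic) | COc1cc(C2Oc3c(OC)c(OC)cc(OC(C)C)c3C(O)C2O)cc(OC)c1OC
F2 | step 10 | methyl 2-[2-(dimethoxymethyl)-5,6-dimethoxy-3-(propan-2-yloxy)phenoxy]-2-(3,4,5-trimethoxyphenyl)acetate (racemic) | COC(=O)C(Oc1c(OC)c(OC)cc(OC(C)C)c1C(OC)OC)c1cc(OC)c(OC)c(OC)c1
F3 | step 10 | 2-[2-(dimethoxymethyl)-5,6-dimethoxy-3-(propan-2-yloxy)phenoxy]-2-(3,4,5-trimethoxyphenyl)acetaldehyde (racemic) | O=CC(Oc1c(OC)c(OC)cc(OC(C)C)c1C(OC)OC)c1cc(OC)c(OC)c(OC)c1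
F4 | step 8 | methyl 2-hydroxy-2-(3,4,5-trimethoxyphenyl)acetate (racemic) | COC(=O)C(O)c1cc(OC)c(OC)c(OC)c1
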